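The data were generated by integration with made-up constants, and the scatter is random.

Follow one molecule of free monomer and ask its chance of still being free at time t.

| flask | free monomer | pre-initiator | remark | time |
|---|---|---|---|---|
| oak | 1.1 M | 8 mM | run made earlier |  |
| ash | 2.4 M | 8 mM | run made earlier |  |
| maple | 1.6 M | 16 mM | run made earlier |  |
| flask | 1.6 M | 8.0 mM |  | 4.0 h |

- oak (time / h: monomer in chains / %, free monomer / %): 0.333: 2.4, 96.0; 0.500: 8.0, 89.1; 0.833: 21.9, 76.6; 1.33: 47.1, 51.3; 2.50: 86.7, 13.3; 4.00: 97.5, 0.7
- ash (time / h: monomer in chains / %, free monomer / %): 0.667: 17.3, 81.5; 1.33: 47.8, 48.8; 2.00: 76.0, 20.3; 2.50: 86.7, 10.1; 3.00: 93.8, 1.3; 4.00: 97.5, 1.0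
- maple (time / h: monomer in chains / %, free monomer / %): 0.333: 6.5, 92.7; 0.667: 28.0, 71.5; 1.00: 52.2, 45.9; 2.00: 90.7, 6.7; 4.00: 98.4, 0

(scatter of a reading: 1 percentage point)

- average number of monomer units in a chain (chains begun, living or dead) at 4.0 h
- part of the free monomer that has reacted at 4.0 h

- the average divides the monomer in chains by the number of chains begun, living and dead together
- steps under discussion: free monomer + initiator -> living end + monomer in chains; free monomer + living end -> monomer in chains + living end; pre-initiator -> initiator; free monomer -> uncatalysed product; free monomer + initiator -> spent initiator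
- the earlier runs do not show the number of chains; that part of a forecast is a guess

Oak and ash differ in charge, yet at 1.33 h they read 51.3% and 48.8% free, so the loss is pseudo-first-order in [free monomer]. But the logarithm of charged over left grows about as time squared in oak, so [living end] climbs steadily. Oak's reading gives 1.63 h for the survival time τ, the time at which that logarithm reaches one, with the logarithm equal to t/τ squared. Maple, with twice the pre-initiator, reads a shorter 1.13 h. The ratio is 1.44, near the root of that doubling, 1.41, so I let τ go as one over the root of [pre-initiator].

The flask has oak's pre-initiator, so I reckon 0.239% free at 4.0 h. But oak holds more at 2.50 h, 13.3%, than τ gives, 9.51%, so I read 99.8% for c, the part of the free monomer reacted, as a high figure. The readings do not count chains, so I put no number on dp, the average number of monomer units in a chain.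

The forecast says c 99% (98% to 99.7%) and dp 800 (400 to 2000), “so dp is about 800, very uncertain”.

The flask gives dp 412 and c 99.3%.

    free monomer + initiator → living end + monomer in chains (k = 0.00429 /M/s)
    free monomer + living end → monomer in chains + living end, rate k2*[living end]*[free monomer] (k = 0.141 /M/s)
    pre-initiator → initiator (k = 6.26 × 10⁻⁵ /s)
    free monomer → uncatalysed product (k = 5.97 × 10⁻⁶ /s)
    free monomer + initiator → spent initiator (k = 7.15 × 10⁻⁵ /M/s)

At 4.00 h the flask holds 0.698% free monomer, more than my 0.239%, with 41% of its pre-initiator still there. For a neighbour flask charged with 0.0020 M of pre-initiator, my rule puts τ at 3.26 h, which reckons 22.2% free at 4.0 h; that neighbour flask holds 24.4%.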